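The target is disconnected (squalene numbering) at its two angular methyl groups. In each cyclohexene ring the methyl on quaternary C6 (C19) is cis to the oxepane oxygen on C7 (C18) and flanks the C10=C11 (C14=C15) olefin. This is the trace of a C6–C11 (C19–C14) cyclopropane, built syn to a C7 (C18) hydroxyl and later opened at its CH2–C11 (CH2–C14) bond. The key step, a twofold hydroxyl-directed methylene transfer, makes four C–C bonds, two rings and four stereocentres in one operation. Its precursor is an ethane-bridged bis(cyclohex-2-enol) with tetrasubstituted ring olefins, homoprenyl chains on C6/C19 and (7S,18S) carbinols.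

Key step: step 9

Remark 1: squalene numbering is used for all intermediates. C2/C23 carry the gem-dimethyl groups, C3/C22 the side-chain oxygen, and C12–C13 is the bridge.
Remark 2: C10 and C15 are formed without control in step 4. All intermediates from step 4 to step 11 are therefore mixtures of epimers at these two centres, which are left undefined in the SMILES. Both centres become trigonal in step 12.

Step 1
Reactants: 1 1,3-dimethoxybenzene
Product: 2 1,5-dimethoxycyclohexa-1,4-diene
Conditions: Li, NH3(l), t-BuOH, THF, −78 to −33 °C; then H2O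
Reagents that add atoms: none
Why: Birch reduction keeps both donor-substituted carbons on the remaining double bonds, so the unconjugated 1,4-diene should form and no stereocentre arises.

Step 2
Reactants: 2 1,5-dimethoxycyclohexa-1,4-diene; 3 5-bromo-2-methylpent-2-ene
Product: 5 2-(4-methylpent-3-en-1-yl)cyclohexane-1,3-dione, via 6-alkylated bis(enol ether) 4 (not isolated)
Conditions: t-BuLi, THF, −78 °C; 3, HMPA, −78 °C to rt; then 1 M HCl, THF, rt
Reagents that add atoms: water (SMILES: O)
Why: Deprotonation removes a doubly allylic proton from the CH2 between the two enol ethers, the pentadienyl anion is alkylated (SN2) at this central carbon by the primary bromide, and enol ether hydrolysis releases the 2-substituted 1,3-dione while the trisubstituted olefin survives brief dilute acid.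

Step 3
Reactants: 5 2-(4-methylpent-3-en-1-yl)cyclohexane-1,3-dione
Product: 6 3-(2-methylpropoxy)-2-(4-methylpent-3-en-1-yl)cyclohex-2-en-1-one
Conditions: i-BuOH, p-TsOH·H2O (cat.), toluene, reflux, Dean–Stark trap
Reagents that add atoms: 2-methylpropan-1-ol (SMILES: CC(C)CO)
Why: Acid-catalysed vinylogous esterification with azeotropic removal of water gives one product because the two carbonyl groups of 5 are equivalent.

Step 4
Reactants: 6 3-(2-methylpropoxy)-2-(4-methylpent-3-en-1-yl)cyclohex-2-en-1-one
Product: 7 (±)-6-methyl-3-(2-methylpropoxy)-2-(4-methylpent-3-en-1-yl)cyclohex-2-en-1-one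
Conditions: LiN(iPr)2, THF, −78 °C; MeI, −78 to 0 °C
Reagents that add atoms: iodomethane (SMILES: CI)
Why: Kinetic α′-deprotonation of a vinylogous ester and SN2 methylation (first half of the Stork–Danheiser sequence) places the future C10/C15 methyl, and the new centre is racemic and is erased in step 12.

Step 5
Reactants: 7 (±)-6-methyl-3-(2-methylpropoxy)-2-(4-methylpent-3-en-1-yl)cyclohex-2-en-1-one; 8 ethynyltrimethylsilane
Product: 10 1-ethynyl-6-methyl-3-(2-methylpropoxy)-2-(4-methylpent-3-en-1-yl)cyclohex-2-en-1-ol, via silylated alkynyl carbinol 9 (not isolated)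
Conditions: 8, n-BuLi, THF, −78 °C; 7, −78 °C to rt; then MeOH, K2CO3 (cat.), rt; H2O
Reagents that add atoms: none
Why: 1,2-Addition of a lithium acetylide to the vinylogous ester carbonyl followed by base-catalysed methanolysis of the C–Si bond avoids acid, so the labile enol ether carbinol survives and a free alkyne terminus is left for the second union, while the carbinol centre is lost in step 6.

Step 6
Reactants: 10 1-ethynyl-6-methyl-3-(2-methylpropoxy)-2-(4-methylpent-3-en-1-yl)cyclohex-2-en-1-ol; 7 (±)-6-methyl-3-(2-methylpropoxy)-2-(4-methylpent-3-en-1-yl)cyclohex-2-en-1-one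
Product: 12 3,3'-(ethyne-1,2-diyl)bis[4-methyl-2-(4-methylpent-3-en-1-yl)cyclohex-2-en-1-one], via alkyne-bridged bis(carbinol) 11 (not isolated)
Conditions: n-BuLi (2.1 equiv), THF, −78 to 0 °C; 7, −78 °C to rt; then 1 M HCl, THF, rt
Reagents that add atoms: water (SMILES: O)
Why: The alkoxide–acetylide dianion adds 1,2 to a second molecule of 7, and aqueous acid then ionises both tertiary carbinols with alkoxy assistance and hydrolyses them (twofold Stork–Danheiser transposition), so both enones appear only after all carbanion chemistry is over.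

Step 7
Reactants: 12 3,3'-(ethyne-1,2-diyl)bis[4-methyl-2-(4-methylpent-3-en-1-yl)cyclohex-2-en-1-one]
Product: 13 3,3'-(ethane-1,2-diyl)bis[4-methyl-2-(4-methylpent-3-en-1-yl)cyclohex-2-en-1-one]
Conditions: H2 (1 atm), RhCl(PPh3)3 (10 mol %), benzene–EtOH, rt
Reagents that add atoms: none
Why: Homogeneous hydrogenation with RhCl(PPh3)3 saturates alkynes and 1,2-disubstituted olefins but leaves tri- and tetrasubstituted olefins and ketones, so only the C12–C13 bridge should take up hydrogen.

Step 8
Reactants: 13 3,3'-(ethane-1,2-diyl)bis[4-methyl-2-(4-methylpent-3-en-1-yl)cyclohex-2-en-1-one]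
Product: 14 (1S,1'S)-3,3'-(ethane-1,2-diyl)bis[4-methyl-2-(4-methylpent-3-en-1-yl)cyclohex-2-en-1-ol] (7S,18S)
Conditions: (R)-2-methyl-CBS-oxazaborolidine (0.4 equiv), catecholborane (3 equiv), toluene, −78 to −40 °C; MeOH, aq NaOH
Reagents that add atoms: none
Why: In this twofold CBS reduction the α-substituted alkenyl arm is the large group and the ring CH2 the small one, so the (R)-catalyst should give the S carbinol at C7 and C18 under catalyst control; catecholborane does not hydroborate the side chains at low temperature, and the double reduction shifts most stereochemical error into a separable (7S,18R) diastereomer.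

Step 9
Reactants: 14 (1S,1'S)-3,3'-(ethane-1,2-diyl)bis[4-methyl-2-(4-methylpent-3-en-1-yl)cyclohex-2-en-1-ol]
Product: 15 (1R,2S,6R,1'R,2'S,6'R)-6,6'-(ethane-1,2-diyl)bis[5-methyl-1-(4-methylpent-3-en-1-yl)bicyclo[4.1.0]heptan-2-ol] (each cyclopropane CH2 syn to its hydroxyl)
Conditions: Et2Zn (4 equiv), CH2Cl2, −20 °C; then CH2I2 (3 equiv, slow addition), −20 to 0 °C
Reagents that add atoms: diiodomethane (SMILES: ICI)
Why: Et2Zn turns both carbinols into zinc alkoxides, these bind the iodomethylzinc carbenoid, and CH2 passes to the adjacent C6=C11 and C19=C14 bonds through the concerted butterfly transition state. The closest known reaction type is the hydroxyl-directed Simmons–Smith cyclopropanation (Furukawa variant) of cyclic allylic alcohols, which is established for ring-fused tetrasubstituted cyclohexenols. Each three-membered ring closes by a suprafacial [2+1] cheletropic addition in which both of its new C–CH2 bonds form together, so a cis ring fusion results. C6 and C19 are set by the neighbouring C7 and C18 carbinols of step 8, because the bound carbenoid reaches only the face that bears the oxygen, and C11 and C14 follow from the suprafacial addition. The step needs site selectivity for the two crowded ring olefins over the two open trisubstituted side-chain olefins, which the rate gain of alkoxide-bound delivery, the small carbenoid excess and the low temperature should secure. Either C10/C15 epimer can react, the one with its methyl on the hydroxyl face through the half-chair that places this methyl pseudo-equatorial.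

Step 10
Reactants: 15 bis(cyclopropyl carbinol) (see step 9)
Product: 16 (3R,22R)-bis(epoxide): 15 in which each side chain ends in an (R)-3,3-dimethyloxiran-2-yl group
Conditions: D-fructose-derived Shi ketone (0.6 equiv), KHSO5 (as 2KHSO5·KHSO4·K2SO4), K2CO3, Bu4NHSO4 (cat.), Na2B4O7 buffer, MeCN–CH2(OMe)2–H2O, 0 °C
Reagents that add atoms: potassium peroxymonosulfate (SMILES: [K+].[O-]S(=O)(=O)OO)
Why: In the Shi epoxidation the dioxirane of the D-fructose ketone attacks trisubstituted olefins through a spiro transition state and should give the R epoxide at C3 and C22 under catalyst control, while cyclopropanes and hindered secondary carbinols are left alone in the basic buffer.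

Step 11
Reactants: 16 (3R,22R)-bis(epoxide)
Product: 18 bis(oxepane) diol with both cyclopropanes intact (3R,7S,18S,22R; each 2,2-dimethyloxepan-3-ol ring fused at C6–C7 or C19–C18), via bis(trimethylsilyl ether) 17 (not isolated)
Conditions: TMSOTf (5 equiv), 2,6-di-tert-butyl-4-methylpyridine (6 equiv), CH2Cl2, −78 °C; then K2CO3, MeOH, rt
Reagents that add atoms: none
Why: This is a silyl triflate-promoted endo-selective epoxide-opening oxacyclisation (7-endo-tet) in which O-silylation loosens the bond to tertiary C2 (C23), which the C7 (C18) oxygen captures; 6-exo attack at C3 is disfavoured because charge builds at the tertiary carbon, the nucleophile is neopentylic and the O–C7–C6–C5 dihedral angle widened by the cyclopropane fits a seven- better than a six-membered ring, the C3/C22–O bonds stay intact so their R configuration is kept, and the hindered pyridine excludes protic acid that would ionise the cyclopropyl carbinols.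

Step 12
Reactants: 18 bis(oxepane) diol with both cyclopropanes intact
Product: 19 (3R,6S,7S,18S,19S,22R)-diene diol (the C3 alcohol of the target, C2-symmetric)
Conditions: dry HCl, CHCl3, 0 °C
Reagents that add atoms: none
Why: This is a protolytic cyclopropane opening with proton loss (the reaction type that turns 9,19-cyclolanostanes into lanostenes): the proton adds to the least substituted carbon, the CH2–C11 (CH2–C14) bond breaks because the tertiary cation at C11 (C14) is remote from oxygen whereas one at C6 (C19) would be β to the ether oxygen, and loss of the C10 (C15) proton under equilibrating conditions gives the tetrasubstituted olefin, merging all C10/C15 epimers while C6 and C19 keep the configuration of step 9.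

Step 13
Reactants: 19 (3R,6S,7S,18S,19S,22R)-diene diol
Product: 20 target
Conditions: Dess–Martin periodinane (1.0 equiv), CH2Cl2, 0 °C
Reagents that add atoms: none
Why: In this Dess–Martin oxidation the two carbinols are remote and equivalent, so one equivalent of oxidant should give a statistical mixture from which the keto alcohol is separated and the diol recycled; the tetrasubstituted olefins and ethers are inert and the new ketone has no epimerisable neighbour.

Compound list
1 | 1,3-dimethoxybenzene | COc1cccc(OC)c1 | starting material
2 | 1,5-dimethoxycyclohexa-1,4-diene | COC1=CCC=C(OC)C1 | intermediate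
3 | 5-bromo-2-methylpent-2-ene | CC(C)=CCCBr | starting material
4 | 1,5-dimethoxy-6-(4-methylpent-3-en-1-yl)cyclohexa-1,4-diene (not isolated) | COC1=CCC=C(OC)C1CCC=C(C)C | intermediate
5 | 2-(4-methylpent-3-en-1-yl)cyclohexane-1,3-dione | CC(C)=CCCC1C(=O)CCCC1=O | intermediate
6 | 3-(2-methylpropoxy)-2-(4-methylpent-3-en-1-yl)cyclohex-2-en-1-one | CC(C)COC1=C(CCC=C(C)C)C(=O)CCC1 | intermediate
7 | (±)-6-methyl-3-(2-methylpropoxy)-2-(4-methylpent-3-en-1-yl)cyclohex-2-en-1-one | CC(C)COC1=C(CCC=C(C)C)C(=O)C(C)CC1 | intermediate
8 | ethynyltrimethylsilane | C#C[Si](C)(C)C | starting material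
9 | 6-methyl-3-(2-methylpropoxy)-2-(4-methylpent-3-en-1-yl)-1-[(trimethylsilyl)ethynyl]cyclohex-2-en-1-ol (not isolated, stereoisomer mixture) | CC(C)COC1=C(CCC=C(C)C)C(O)(C#C[Si](C)(C)C)C(C)CC1 | intermediate
10 | 1-ethynyl-6-methyl-3-(2-methylpropoxy)-2-(4-methylpent-3-en-1-yl)cyclohex-2-en-1-ol (stereoisomer mixture) | CC(C)COC1=C(CCC=C(C)C)C(O)(C#C)C(C)CC1 | intermediate
11 | 1,1'-(ethyne-1,2-diyl)bis[6-methyl-3-(2-methylpropoxy)-2-(4-methylpent-3-en-1-yl)cyclohex-2-en-1-ol] (not isolated, stereoisomer mixture) | CC(C)COC1=C(CCC=C(C)C)C(O)(C#CC2(O)C(C)CCC(OCC(C)C)=C2CCC=C(C)C)C(C)CC1 | intermediate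
12 | 3,3'-(ethyne-1,2-diyl)bis[4-methyl-2-(4-methylpent-3-en-1-yl)cyclohex-2-en-1-one] (C10/C15 epimers) | CC1CCC(=O)C(CCC=C(C)C)=C1C#CC1=C(CCC=C(C)C)C(=O)CCC1C | intermediate
13 | 3,3'-(ethane-1,2-diyl)bis[4-methyl-2-(4-methylpent-3-en-1-yl)cyclohex-2-en-1-one] (C10/C15 epimers) | CC1CCC(=O)C(CCC=C(C)C)=C1CCC1=C(CCC=C(C)C)C(=O)CCC1C | intermediate
14 | (1S,1'S)-3,3'-(ethane-1,2-diyl)bis[4-methyl-2-(4-methylpent-3-en-1-yl)cyclohex-2-en-1-ol], key-step precursor (C10/C15 epimers) | CC1CC[C@H](O)C(CCC=C(C)C)=C1CCC1=C(CCC=C(C)C)[C@@H](O)CCC1C | intermediate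
15 | (1R,2S,6R,1'R,2'S,6'R)-6,6'-(ethane-1,2-diyl)bis[5-methyl-1-(4-methylpent-3-en-1-yl)bicyclo[4.1.0]heptan-2-ol], key-step product (C10/C15 epimers) | CC1CC[C@H](O)[C@]2(CCC=C(C)C)C[C@]12CC[C@]12C[C@@]1(CCC=C(C)C)[C@@H](O)CCC2C | intermediate
16 | (3R,22R)-bis(epoxide) of 15 | CC1CC[C@H](O)[C@]2(CC[C@H]3OC3(C)C)C[C@]12CC[C@]12C[C@@]1(CC[C@H]3OC3(C)C)[C@@H](O)CCC2C | intermediate
17 | bis(trimethylsilyl ether) of 18 (not isolated) | CC1CC[C@@H]2OC(C)(C)[C@H](O[Si](C)(C)C)CC[C@]23C[C@]13CC[C@]12C[C@]13CC[C@@H](O[Si](C)(C)C)C(C)(C)O[C@H]3CCC2C | intermediate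
18 | bis(oxepane) diol with C6–C11 and C19–C14 cyclopropanes (3R,7S,18S,22R) | CC1CC[C@@H]2OC(C)(C)[C@H](O)CC[C@]23C[C@]13CC[C@]12C[C@]13CC[C@@H](O)C(C)(C)O[C@H]3CCC2C | intermediate
19 | (3R,6S,7S,18S,19S,22R)-diene diol, C2-symmetric | CC1=C(CCC2=C(C)CC[C@@H]3OC(C)(C)[C@H](O)CC[C@@]23C)[C@]2(C)CC[C@@H](O)C(C)(C)O[C@H]2CC1 | intermediate
20 | target (6S,7S,18S,19S,22R) | CC1=C(CCC2=C(C)CC[C@@H]3OC(C)(C)[C@H](O)CC[C@@]23C)[C@]2(C)CCC(=O)C(C)(C)O[C@H]2CC1 | target

Total step count: 13. Longest linear sequence: 13 steps (1 to 20). Compound 7 enters twice (steps 5 and 6), and 3 and 8 are purchased.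

Steps most likely to fail

1. Step 9 (key step).
- What may go wrong: methylene transfer to the crowded tetrasubstituted ring olefins may be slow, most of all in halves whose C10/C15 methyl lies on the hydroxyl face. Carbenoid that is not bound to an alkoxide could then begin to attack the open side-chain olefins.
- Fallback: the order of oxygen and methylene transfer is reversed so that no competing olefin is left. It sets out from 14.
- Shi epoxidation under the conditions of step 10 should take the two side-chain olefins first. The bulky dioxirane is slow with tetrasubstituted olefins, and the ring olefins are further deactivated by their allylic oxygen. This should give the side-chain bis(epoxide) of the bis(cyclohexenol) F1.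
- F1 is then treated with a large excess of Et2Zn/CH2I2 in CH2Cl2–DME at −20 °C, still under alkoxide direction. DME keeps ZnI2 complexed so that the epoxides are not opened.
- The route is rejoined at 16.

2. Step 11.
- What may go wrong: the carbinol oxygen may attack C3/C22 (6-exo mode), or the tertiary cation may lose a proton or undergo a hydride shift before the seven-membered ring closes.
- Fallback: the rings are closed on the olefins, where Markovnikov addition alone fixes the regiochemistry, and the carbinol centres are set afterwards. It sets out from 15.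
- A divalent mercury salt, Hg(OCOCF3)2 (2.1 equiv, CH2Cl2, −20 °C), should react with the olefins much faster than with the cyclopropanes. Intramolecular alkoxymercuration puts oxygen on tertiary C2/C23 and mercury on C3/C22, giving the bis(3-mercurio-oxepane) F2.
- Oxidative demercuration (NaBH4, O2, DMF) should give the C3/C22-epimeric bis(oxepane) diols F3.
- Dess–Martin oxidation of F3 should give the bis(oxepan-3-one) F4.
- Twofold CBS reduction with (S)-2-methyl-CBS-oxazaborolidine and BH3·SMe2 (quaternary C2/C23 as the large arm) should set 3R,22R.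
- The route is rejoined at 18.

3. Step 12.
- What may go wrong: the C7–O and C18–O bonds are cyclopropylcarbinyl ether bonds and may ionise with ring enlargement, in competition with protonation of the cyclopropanes. Alkyl or hydride shifts in the C11/C14 cations are a second risk.
- Fallback: a soft metal electrophile replaces the proton, so no strong acid is present. It sets out from 18.
- Hg(OCOCF3)2 (2.2 equiv, CH2Cl2, 0 °C to rt) should attack the least hindered cyclopropane carbon. As is known for cyclopropyl carbinol derivatives, it should cleave the CH2–C bond remote from oxygen.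
- Loss of the C10/C15 protons then gives the bis(mercuriomethyl) diene diol F5.
- Alkaline NaBH4 (THF–H2O, 0 °C) replaces mercury by hydrogen. Fast hydrogen transfer should outrun re-closure of the homoallyl radical.
- The route is rejoined at 19.

Further compounds
F1 | step 9 | side-chain (3R,22R)-bis(epoxide) of 14 | CC1CC[C@H](O)C(CC[C@H]2OC2(C)C)=C1CCC1=C(CC[C@H]2OC2(C)C)[C@@H](O)CCC1C
F2 | step 11 | bis(oxepane) with trifluoroacetoxymercurio groups on C3 and C22, cyclopropanes intact | CC1CC[C@@H]2OC(C)(C)C([Hg]OC(=O)C(F)(F)F)CC[C@]23C[C@]13CC[C@]12C[C@]13CCC([Hg]OC(=O)C(F)(F)F)C(C)(C)O[C@H]3CCC2C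
F3 | step 11 | bis(oxepane) diol, epimeric at C3 and C22, cyclopropanes intact | CC1CC[C@@H]2OC(C)(C)C(O)CC[C@]23C[C@]13CC[C@]12C[C@]13CCC(O)C(C)(C)O[C@H]3CCC2C
F4 | step 11 | bis(oxepan-3-one), cyclopropanes intact | CC1CC[C@@H]2OC(C)(C)C(=O)CC[C@]23C[C@]13CC[C@]12C[C@]13CCC(=O)C(C)(C)O[C@H]3CCC2C
F5 | step 12 | diene diol 19 with trifluoroacetoxymercuriomethyl groups on C6 and C19 in place of the methyl groups | CC1=C(CCC2=C(C)CC[C@@H]3OC(C)(C)[C@H](O)CC[C@@]23C[Hg]OC(=O)C(F)(F)F)[C@]2(C[Hg]OC(=O)C(F)(F)F)CC[C@@H](O)C(C)(C)O[C@H]2CC1
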